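A direct plan would C-prenylate 2,6-dihydroxy-4-methoxybenzaldehyde A1 to aldehyde A2, etherify one hydroxyl with 2-chloro-1-(2,4,5-trimethoxyphenyl)ethanone A3 to keto aldehyde A4, close ring C at C3–C4 by a carbene-catalysed crossed benzoin reaction to 3-hydroxyisoflavanone A5, and dehydrate. Its weakest steps would be:
- the C-prenylation, in which O-alkylation and double alkylation of the ambident phenoxide would compete;
- the etherification, which would have to tell apart two hydroxyls that are both hydrogen bonded to the formyl group and stop before aldol closure to a 2-aroylbenzofuran;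
- the benzoin closure with dehydration, in which an electron-rich, doubly ortho-substituted aldehyde would be a reluctant acyl anion source and a tertiary alcohol would be made only to be removed.

**Strategy.** The new route cuts ring A away from the pyranone at two neighbouring bonds, C8a–O1 and C4a–C4, exactly the pair an aryne can form. 3,5-Dimethoxy-4-prenylbenzyne, released from a silyl triflate that descends from a mirror-symmetric phenol, would insert into the carboxyl C–O bond of 3-methoxy-2-(2,4,5-trimethoxyphenyl)acrylic acid. The phenoxide so formed closes ring C by addition to the β-methoxy enone and loss of methanol. One operation joins both halves, builds the pyranone and places the prenyl group at C6, since the symmetry of the precursor and the C5 methoxy group beside the triple bond leave one outcome. Phenoxide C-prenylation, hydroxyl discrimination, benzoin closure and dehydration all disappear.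

Key step: step 10

The target is achiral, so no stereocentre has to be set. Assumption: ester 17 and acid 18 are taken on as E/Z mixtures, because the alkene geometry is lost when ring C closes.

Step 1
Reactants: 1 3,5-dimethoxyphenol
Product: 2 (3,5-dimethoxyphenoxy)tri(propan-2-yl)silane
Conditions: TIPSCl (1.1 equiv), imidazole (2.0 equiv), DMF, rt
Reagents that add atoms: chlorotri(propan-2-yl)silane (TIPSCl), CC(C)[Si](Cl)(C(C)C)C(C)C
Why: Imidazole-promoted silylation of a phenol gives a bulky, poorly coordinating silyl ether that is stable to butyllithium and should not direct metalation to its own ortho positions in step 2.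

Step 2
Reactants: 2 (3,5-dimethoxyphenoxy)tri(propan-2-yl)silane; 3 prenyl bromide (1-bromo-3-methylbut-2-ene)
Product: 5 [3,5-dimethoxy-4-(3-methylbut-2-en-1-yl)phenoxy]tri(propan-2-yl)silane, via aryllithium 4 (not isolated)
Conditions: n-BuLi (1.2 equiv), THF, 0 °C to rt, 2 h; then 3 (1.3 equiv), −78 °C to rt
Reagents that add atoms: none
Why: Directed ortho-metalation at the one position flanked by two methoxy groups (as in the 2-lithiation of 1,3-dimethoxybenzene) and SN2 alkylation of the aryllithium at the primary carbon of 3 should give a single C-prenyl isomer, because 2 has a mirror plane and the side chain enters between the two oxygens that become O5 and O7.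

Step 3
Reactants: 5 [3,5-dimethoxy-4-(3-methylbut-2-en-1-yl)phenoxy]tri(propan-2-yl)silane
Product: 6 3,5-dimethoxy-4-(3-methylbut-2-en-1-yl)phenol
Conditions: Bu4NF (1.1 equiv), THF, 0 °C; aq. NH4Cl
Reagents that add atoms: none
Why: Fluoride cleavage of an aryl silyl ether, driven by the strong Si–F bond, should free the phenol without touching the methyl ethers or the alkene.

Step 4
Reactants: 6 3,5-dimethoxy-4-(3-methylbut-2-en-1-yl)phenol
Product: 7 3,5-dimethoxy-4-(3-methylbut-2-en-1-yl)phenyl N-(propan-2-yl)carbamate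
Conditions: iPrNCO (1.5 equiv), Et3N (0.2 equiv), CH2Cl2, rt
Reagents that add atoms: 2-isocyanatopropane (isopropyl isocyanate), CC(C)N=C=O
Why: Base-catalysed addition of the phenol to an isocyanate gives an O-aryl carbamate, a strong directing group for ortho-lithiation that can later be removed by mild base.

Step 5
Reactants: 7 3,5-dimethoxy-4-(3-methylbut-2-en-1-yl)phenyl N-(propan-2-yl)carbamate
Product: 11 3,5-dimethoxy-4-(3-methylbut-2-en-1-yl)-2-(trimethylsilyl)phenyl N-(propan-2-yl)carbamate, via N-silyl carbamate 8 (not isolated), via ortho-lithiated carbamate 9 (not isolated), via doubly silylated carbamate 10 (not isolated)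
Conditions: TBSOTf (1.1 equiv), TMEDA (1.1 equiv), Et2O, 0 °C to rt; then TMEDA (2.0 equiv), n-BuLi (2.0 equiv), −78 °C, 1 h; TMSCl (3.0 equiv), −78 °C to rt; cold aq. NaHSO4
Reagents that add atoms: chlorotrimethylsilane, C[Si](C)(C)Cl
Why: Directed ortho-metalation of an O-aryl carbamate whose N–H is masked in the flask as the N-silyl derivative should occur at one of the two symmetry-equivalent ortho positions, each activated by the carbamate and a methoxy group, faster at −78 °C than deprotonation of the prenyl methylene, and trapping with TMSCl followed by hydrolysis of the N–Si bond on work-up gives 11.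

Step 6
Reactants: 11 3,5-dimethoxy-4-(3-methylbut-2-en-1-yl)-2-(trimethylsilyl)phenyl N-(propan-2-yl)carbamate
Product: 13 3,5-dimethoxy-4-(3-methylbut-2-en-1-yl)-2-(trimethylsilyl)phenyl trifluoromethanesulfonate, via silyl phenol 12 (not isolated)
Conditions: DBU (1.5 equiv), Et2NH (1.2 equiv), MeCN, 40 °C; then PhNTf2 (1.5 equiv), rt
Reagents that add atoms: N-phenylbis(trifluoromethanesulfonimide), O=S(=O)(N(c1ccccc1)S(=O)(=O)C(F)(F)F)C(F)(F)F
Why: E1cB cleavage of the N-monosubstituted carbamate (isopropyl isocyanate is lost and trapped by diethylamine) frees the phenoxide, which PhNTf2 triflates in the same flask, the standard one-pot route to ortho-silylaryl triflates, with no acid to attack the electron-rich aryl–silicon bond or the alkene.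

Step 7
Reactants: 14 1,2,4-trimethoxybenzene; 15 methyl chlorooxoacetate
Product: 16 methyl 2-oxo-2-(2,4,5-trimethoxyphenyl)acetate
Conditions: TiCl4 (1.1 equiv), 15 (1.1 equiv), CH2Cl2, −20 to 0 °C; ice water
Reagents that add atoms: none
Why: Friedel–Crafts acylation by the acid chloride end of 15 should occur at C5 of 14, the only position para to one methoxy group and ortho to another, and TiCl4 at low temperature is chosen to spare the methoxy group that ends up ortho to the ketone.

Step 8
Reactants: 16 methyl 2-oxo-2-(2,4,5-trimethoxyphenyl)acetate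
Product: 17 methyl 3-methoxy-2-(2,4,5-trimethoxyphenyl)prop-2-enoate (E/Z mixture)
Conditions: Ph3P(CH2OMe)Cl (1.5 equiv), KOtBu (1.45 equiv), THF, 0 °C; then 16, 0 °C to rt
Reagents that add atoms: (methoxymethyl)triphenylphosphonium chloride, COC[P+](c1ccccc1)(c1ccccc1)c1ccccc1.[Cl-]
Why: Wittig reaction of the unstabilised methoxymethylidene ylide with the activated keto group of an aryl glyoxylate is the standard entry to β-methoxyacrylates and leaves the ester untouched.

Step 9
Reactants: 17 methyl 3-methoxy-2-(2,4,5-trimethoxyphenyl)prop-2-enoate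
Product: 18 3-methoxy-2-(2,4,5-trimethoxyphenyl)prop-2-enoic acid (E/Z mixture)
Conditions: LiOH·H2O (3 equiv), THF/MeOH/H2O, 40 °C; then 1 M HCl to pH 3, 0 °C
Reagents that add atoms: lithium hydroxide, [Li+].[OH-]
Why: Saponification of the methyl ester (BAc2) should proceed without attack at the β-carbon of the vinylogous carbonate under these mild conditions, and brief cold acidification spares the enol ether.

Step 10
Reactants: 13 3,5-dimethoxy-4-(3-methylbut-2-en-1-yl)-2-(trimethylsilyl)phenyl trifluoromethanesulfonate; 18 3-methoxy-2-(2,4,5-trimethoxyphenyl)prop-2-enoic acid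
Product: 21 5,7-dimethoxy-6-(3-methylbut-2-en-1-yl)-3-(2,4,5-trimethoxyphenyl)-4H-chromen-4-one, via aryne 19 (not isolated), via hydroxyaryl enone 20 (not isolated)
Conditions: 13 (1.5 equiv), 18 (1.0 equiv), CsF (4.0 equiv), THF (0.02 M), 125 °C, sealed tube, 24 h
Reagents that add atoms: none
Why: Fluoride removes the silyl group of 13 and loss of triflate gives aryne 19; the carboxylate of 18 adds through oxygen to C1 (the former triflate carbon), the aryne carbon remote from the C3 methoxy group, because this places the developing aryl anion at C2 beside the electron-withdrawing C–O bond and because C1 is flanked only by hydrogen. The aryl anion then attacks its own ester carbonyl through a four-membered transition state and the acyl group shifts from oxygen to carbon, which leaves the phenoxide of ketone 20; this net insertion of an aryne into the carboxyl C–O bond is the known reaction of arynes with carboxylic acids, which gives ortho-hydroxyaryl ketones and, with unsaturated acids, chromanones and flavones by conjugate cyclisation in the same flask. The phenoxide closes ring C by 6-endo-trig conjugate addition to the β-methoxy enone and loss of methoxide, the usual chromone closure of ortho-hydroxyaryl β-alkoxy enones, so both alkene geometries of 18 converge. No stereocentre is formed. The step needs one regiochemical outcome, oxygen on C1 and acyl on C2, which the methoxy group beside the triple bond secures, and it needs acyl transfer to outrun protonation of the aryl anion, which high temperature in THF favours. Because 13 descends from a phenol with a mirror plane through C1 and C4, this single selectivity also fixes the prenyl group at C6 of the chromone and not at C8.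

Step 11
Reactants: 21 5,7-dimethoxy-6-(3-methylbut-2-en-1-yl)-3-(2,4,5-trimethoxyphenyl)-4H-chromen-4-one
Product: 23 5-hydroxy-7-methoxy-6-(3-methylbut-2-en-1-yl)-3-(2,4,5-trimethoxyphenyl)-4H-chromen-4-one, via boron chelate 22 (not isolated)
Conditions: BCl3 (1 M in CH2Cl2, 2.0 equiv), CH2Cl2, −78 to −30 °C; cold sat. aq. NaHCO3
Reagents that add atoms: none
Why: Chelation-controlled ether cleavage, in which BCl3 binds the C4 carbonyl and the C5 methoxy oxygen in a six-membered chelate and chloride removes the methyl group by SN2, should spare the C7 and the three ring B methoxy groups, which cannot form such a chelate, while low temperature, the boron-bound oxygen in 22 and a buffered quench are meant to keep the prenyl alkene from acid-induced cyclisation.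

**Compound list**
1 | 3,5-dimethoxyphenol | COc1cc(O)cc(OC)c1 | starting material
2 | (3,5-dimethoxyphenoxy)tri(propan-2-yl)silane | COc1cc(OC)cc(O[Si](C(C)C)(C(C)C)C(C)C)c1 | intermediate
3 | prenyl bromide (1-bromo-3-methylbut-2-ene) | CC(C)=CCBr | starting material
4 | [2,6-dimethoxy-4-(triisopropylsilyloxy)phenyl]lithium | [Li]c1c(OC)cc(O[Si](C(C)C)(C(C)C)C(C)C)cc1OC | intermediate
5 | [3,5-dimethoxy-4-(3-methylbut-2-en-1-yl)phenoxy]tri(propan-2-yl)silane | COc1cc(O[Si](C(C)C)(C(C)C)C(C)C)cc(OC)c1CC=C(C)C | intermediate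
6 | 3,5-dimethoxy-4-(3-methylbut-2-en-1-yl)phenol | COc1cc(O)cc(OC)c1CC=C(C)C | intermediate
7 | 3,5-dimethoxy-4-(3-methylbut-2-en-1-yl)phenyl N-(propan-2-yl)carbamate | COc1cc(OC(=O)NC(C)C)cc(OC)c1CC=C(C)C | intermediate
8 | 3,5-dimethoxy-4-(3-methylbut-2-en-1-yl)phenyl N-[tert-butyl(dimethyl)silyl]-N-(propan-2-yl)carbamate | COc1cc(OC(=O)N(C(C)C)[Si](C)(C)C(C)(C)C)cc(OC)c1CC=C(C)C | intermediate
9 | 2-lithio derivative of 8 (lithium between the carbamate and a methoxy group) | COc1cc(OC(=O)N(C(C)C)[Si](C)(C)C(C)(C)C)c([Li])c(OC)c1CC=C(C)C | intermediate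
10 | 3,5-dimethoxy-4-(3-methylbut-2-en-1-yl)-2-(trimethylsilyl)phenyl N-[tert-butyl(dimethyl)silyl]-N-(propan-2-yl)carbamate | COc1cc(OC(=O)N(C(C)C)[Si](C)(C)C(C)(C)C)c([Si](C)(C)C)c(OC)c1CC=C(C)C | intermediate
11 | 3,5-dimethoxy-4-(3-methylbut-2-en-1-yl)-2-(trimethylsilyl)phenyl N-(propan-2-yl)carbamate | COc1cc(OC(=O)NC(C)C)c([Si](C)(C)C)c(OC)c1CC=C(C)C | intermediate
12 | 3,5-dimethoxy-4-(3-methylbut-2-en-1-yl)-2-(trimethylsilyl)phenol | COc1cc(O)c([Si](C)(C)C)c(OC)c1CC=C(C)C | intermediate
13 | 3,5-dimethoxy-4-(3-methylbut-2-en-1-yl)-2-(trimethylsilyl)phenyl trifluoromethanesulfonate | COc1cc(OS(=O)(=O)C(F)(F)F)c([Si](C)(C)C)c(OC)c1CC=C(C)C | intermediate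
14 | 1,2,4-trimethoxybenzene | COc1ccc(OC)c(OC)c1 | starting material
15 | methyl chlorooxoacetate | COC(=O)C(Cl)=O | starting material
16 | methyl 2-oxo-2-(2,4,5-trimethoxyphenyl)acetate | COC(=O)C(=O)c1cc(OC)c(OC)cc1OC | intermediate
17 | methyl 3-methoxy-2-(2,4,5-trimethoxyphenyl)prop-2-enoate (E/Z mixture) | COC=C(C(=O)OC)c1cc(OC)c(OC)cc1OC | intermediate
18 | 3-methoxy-2-(2,4,5-trimethoxyphenyl)prop-2-enoic acid (E/Z mixture) | COC=C(C(=O)O)c1cc(OC)c(OC)cc1OC | intermediate
19 | 3,5-dimethoxy-4-(3-methylbut-2-en-1-yl)benzyne (1,2-didehydrobenzene, triple bond C1–C2) | COC1=CC#CC(OC)=C1CC=C(C)C | intermediate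
20 | 1-[6-hydroxy-2,4-dimethoxy-3-(3-methylbut-2-en-1-yl)phenyl]-3-methoxy-2-(2,4,5-trimethoxyphenyl)prop-2-en-1-one | COC=C(C(=O)c1c(O)cc(OC)c(CC=C(C)C)c1OC)c1cc(OC)c(OC)cc1OC | intermediate
21 | 5,7-dimethoxy-6-(3-methylbut-2-en-1-yl)-3-(2,4,5-trimethoxyphenyl)-4H-chromen-4-one | COc1cc(OC)c(-c2coc3cc(OC)c(CC=C(C)C)c(OC)c3c2=O)cc1OC | intermediate
22 | 5-(dichloroboryloxy)-7-methoxy-6-(3-methylbut-2-en-1-yl)-3-(2,4,5-trimethoxyphenyl)-4H-chromen-4-one (boron chelated to the C4 carbonyl) | COc1cc(OC)c(-c2coc3cc(OC)c(CC=C(C)C)c(OB(Cl)Cl)c3c2=O)cc1OC | intermediate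
23 | 5-hydroxy-7-methoxy-6-(3-methylbut-2-en-1-yl)-3-(2,4,5-trimethoxyphenyl)-4H-chromen-4-one (achiral) | COc1cc(OC)c(-c2coc3cc(OC)c(CC=C(C)C)c(O)c3c2=O)cc1OC | target

**Step count.** Total: 11 steps. Longest linear sequence: 8 steps (steps 1 to 6, 10 and 11 from 3,5-dimethoxyphenol); the acid branch has 3 steps (7 to 9).

**Steps most likely to fail**

Step 10. The aryl anion formed after carboxylate addition may be protonated before it transfers the acyl group, because the carbonyl of a β-methoxyacrylate is a weak electrophile, so that only the O-aryl ester would result. The electron-rich aryne may also be consumed by ene reaction with prenyl side chains. The fallback would replace the aryne by a polar acylation; it sets out from ortho-lithiated carbamate 9 (made as in step 5) and acid 18 and comes back to the route at hydroxyaryl enone 20. Acid 18 would be converted (CDI, then MeNHOMe·HCl, CH2Cl2) into the Weinreb amide N,3-dimethoxy-N-methyl-2-(2,4,5-trimethoxyphenyl)prop-2-enamide F1. Addition of 9 to this amide at −78 °C and aqueous work-up, which also removes the N-silyl group, should give the keto carbamate 3,5-dimethoxy-2-[3-methoxy-2-(2,4,5-trimethoxyphenyl)prop-2-enoyl]-4-(3-methylbut-2-en-1-yl)phenyl N-(propan-2-yl)carbamate F2. DBU and Et2NH in MeCN at 40 °C would then remove the carbamate as in step 6 and release the phenoxide of 20, which should close to 21 in the same flask.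

Step 11. The Lewis acid, or hydrogen chloride formed from traces of moisture, may add to or ionise the trisubstituted alkene, with hydrochlorination or ring closure of the side chain onto the freed C5 oxygen. The fallback would carry an allyl group through the demethylation and turn it into the prenyl group afterwards; it sets out from aryllithium 4 and comes back at target 23. Quenching 4 with allyl bromide in place of 3 should give [3,5-dimethoxy-4-(prop-2-en-1-yl)phenoxy]tri(propan-2-yl)silane F3. Steps 3 to 6 applied unchanged would lead through 3,5-dimethoxy-4-(prop-2-en-1-yl)phenol F4, its N-(propan-2-yl)carbamate F5, the N-silyl carbamate F6, its ortho-lithio derivative F7, the doubly silylated carbamate F8, the ortho-silyl carbamate F9 and the ortho-silyl phenol F10 to the allyl silyl triflate F11. With acid 18 and CsF as in step 10, the allyl aryne F12 should pass through the allyl hydroxyaryl enone F13 to 6-allyl-5,7-dimethoxy-3-(2,4,5-trimethoxyphenyl)-4H-chromen-4-one F14. BCl3 would now meet only a monosubstituted alkene, which does not ionise, and should give through the boron chelate F15 the 6-allyl-5-hydroxy-7-methoxy isoflavone F16. Cross-metathesis with 2-methylbut-2-ene (second-generation Grubbs catalyst, CH2Cl2, 40 °C) should then give 23.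

Step 5. Butyllithium may deprotonate the benzylic and allylic methylene of the prenyl group, which lies between two methoxy groups, instead of the ring, or the lithiated carbamate may suffer carbamoyl migration to carbon on warming. The fallback would replace deprotonation by halogen–lithium exchange and an oxygen-to-carbon silyl shift; it sets out from phenol 6 and comes back at silyl triflate 13. NBS (1.0 equiv, CH2Cl2, −78 °C) should brominate one of the two equivalent ortho positions to give 2-bromo-3,5-dimethoxy-4-(3-methylbut-2-en-1-yl)phenol F17. Hexamethyldisilazane would convert it into the aryl trimethylsilyl ether F18. n-BuLi at −100 °C would exchange bromine for lithium to give aryllithium F19, in which silicon migrates from oxygen to carbon (retro-Brook rearrangement) to leave the lithium salt of silyl phenol 12, and Tf2O would then give 13.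

**Further compounds**
F1 | step 10 | N,3-dimethoxy-N-methyl-2-(2,4,5-trimethoxyphenyl)prop-2-enamide | COC=C(C(=O)N(C)OC)c1cc(OC)c(OC)cc1OC
F2 | step 10 | 3,5-dimethoxy-2-[3-methoxy-2-(2,4,5-trimethoxyphenyl)prop-2-enoyl]-4-(3-methylbut-2-en-1-yl)phenyl N-(propan-2-yl)carbamate | COC=C(C(=O)c1c(OC(=O)NC(C)C)cc(OC)c(CC=C(C)C)c1OC)c1cc(OC)c(OC)cc1OC
F3 | step 11 | [3,5-dimethoxy-4-(prop-2-en-1-yl)phenoxy]tri(propan-2-yl)silane | COc1cc(O[Si](C(C)C)(C(C)C)C(C)C)cc(OC)c1CC=C
F4 | step 11 | 3,5-dimethoxy-4-(prop-2-en-1-yl)phenol | COc1cc(O)cc(OC)c1CC=C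
F5 | step 11 | 3,5-dimethoxy-4-(prop-2-en-1-yl)phenyl N-(propan-2-yl)carbamate | COc1cc(OC(=O)NC(C)C)cc(OC)c1CC=C
F6 | step 11 | 3,5-dimethoxy-4-(prop-2-en-1-yl)phenyl N-[tert-butyl(dimethyl)silyl]-N-(propan-2-yl)carbamate | COc1cc(OC(=O)N(C(C)C)[Si](C)(C)C(C)(C)C)cc(OC)c1CC=C
F7 | step 11 | 2-lithio derivative of F6 | COc1cc(OC(=O)N(C(C)C)[Si](C)(C)C(C)(C)C)c([Li])c(OC)c1CC=C
F8 | step 11 | 3,5-dimethoxy-4-(prop-2-en-1-yl)-2-(trimethylsilyl)phenyl N-[tert-butyl(dimethyl)silyl]-N-(propan-2-yl)carbamate | COc1cc(OC(=O)N(C(C)C)[Si](C)(C)C(C)(C)C)c([Si](C)(C)C)c(OC)c1CC=C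
F9 | step 11 | 3,5-dimethoxy-4-(prop-2-en-1-yl)-2-(trimethylsilyl)phenyl N-(propan-2-yl)carbamate | COc1cc(OC(=O)NC(C)C)c([Si](C)(C)C)c(OC)c1CC=C
F10 | step 11 | 3,5-dimethoxy-4-(prop-2-en-1-yl)-2-(trimethylsilyl)phenol | COc1cc(O)c([Si](C)(C)C)c(OC)c1CC=C
F11 | step 11 | 3,5-dimethoxy-4-(prop-2-en-1-yl)-2-(trimethylsilyl)phenyl trifluoromethanesulfonate | COc1cc(OS(=O)(=O)C(F)(F)F)c([Si](C)(C)C)c(OC)c1CC=C
F12 | step 11 | 3,5-dimethoxy-4-(prop-2-en-1-yl)benzyne | COC1=CC#CC(OC)=C1CC=C
F13 | step 11 | 1-[6-hydroxy-2,4-dimethoxy-3-(prop-2-en-1-yl)phenyl]-3-methoxy-2-(2,4,5-trimethoxyphenyl)prop-2-en-1-one | COC=C(C(=O)c1c(O)cc(OC)c(CC=C)c1OC)c1cc(OC)c(OC)cc1OC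
F14 | step 11 | 5,7-dimethoxy-6-(prop-2-en-1-yl)-3-(2,4,5-trimethoxyphenyl)-4H-chromen-4-one | COc1cc(OC)c(-c2coc3cc(OC)c(CC=C)c(OC)c3c2=O)cc1OC
F15 | step 11 | 5-(dichloroboryloxy)-7-methoxy-6-(prop-2-en-1-yl)-3-(2,4,5-trimethoxyphenyl)-4H-chromen-4-one | COc1cc(OC)c(-c2coc3cc(OC)c(CC=C)c(OB(Cl)Cl)c3c2=O)cc1OC
F16 | step 11 | 5-hydroxy-7-methoxy-6-(prop-2-en-1-yl)-3-(2,4,5-trimethoxyphenyl)-4H-chromen-4-one | COc1cc(OC)c(-c2coc3cc(OC)c(CC=C)c(O)c3c2=O)cc1OC
F17 | step 5 | 2-bromo-3,5-dimethoxy-4-(3-methylbut-2-en-1-yl)phenol | COc1cc(O)c(Br)c(OC)c1CC=C(C)C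
F18 | step 5 | [2-bromo-3,5-dimethoxy-4-(3-methylbut-2-en-1-yl)phenoxy]trimethylsilane | COc1cc(O[Si](C)(C)C)c(Br)c(OC)c1CC=C(C)C
F19 | step 5 | [2,4-dimethoxy-3-(3-methylbut-2-en-1-yl)-6-(trimethylsilyloxy)phenyl]lithium | COc1cc(O[Si](C)(C)C)c([Li])c(OC)c1CC=C(C)C
A1 | direct plan | 2,6-dihydroxy-4-methoxybenzaldehyde | COc1cc(O)c(C=O)c(O)c1
A2 | direct plan | 2,6-dihydroxy-4-methoxy-3-(3-methylbut-2-en-1-yl)benzaldehyde | COc1cc(O)c(C=O)c(O)c1CC=C(C)C
A3 | direct plan | 2-chloro-1-(2,4,5-trimethoxyphenyl)ethan-1-one | COc1cc(OC)c(C(=O)CCl)cc1OC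
A4 | direct plan | 2-hydroxy-4-methoxy-3-(3-methylbut-2-en-1-yl)-6-[2-oxo-2-(2,4,5-trimethoxyphenyl)ethoxy]benzaldehyde | COc1cc(OCC(=O)c2cc(OC)c(OC)cc2OC)c(C=O)c(O)c1CC=C(C)C
A5 | direct plan | 3,5-dihydroxy-7-methoxy-6-(3-methylbut-2-en-1-yl)-3-(2,4,5-trimethoxyphenyl)-2,3-dihydro-4H-chromen-4-one (racemic) | COc1cc2OCC(O)(c3cc(OC)c(OC)cc3OC)C(=O)c2c(O)c1CC=C(C)C
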